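(The runs were generated by integration with constants of no real substance; the scatter is artificial.)

If J is lost by a second route besides the one into Q, the curve of Q in the red run can be drawn with two constants, both read from its readings.

| setting | red | teal | ochre | grey | blue |
|---|---|---|---|---|---|
| L | 300 mM | 150 mM | 300 mM | 300 mM | 300 mM |
| J | 240 mM | 90.0 mM | 240 mM | 360 mM | 240 mM |
| X | 30.0 mM | 30.0 mM | 15.0 mM | 30.0 mM | 30.0 mM |
| Q |  |  |  |  | 90.0 mM |
| time |  |  |  |  | 15 min |

| run | time / min | [Q] / mM |
|---|---|---|
| red run | 1.1 | 29.1 |
| red run | 3.5 | 71.0 |
| red run | 6.6 | 99.4 |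
| red run | 10 | 112.3 |
| red run | 15 | 121.2 |
| teal run | 1.1 | 9.6 |
| teal run | 3.5 | 22.2 |
| teal run | 6.6 | 30.6 |
| teal run | 10 | 35.9 |
| teal run | 15 | 39.2 |
| ochre run | 1.1 | 16.1 |
| ochre run | 3.5 | 40.1 |
| ochre run | 6.6 | 60.9 |
| ochre run | 10 | 72.5 |
| ochre run | 15 | 81.3 |
| grey run | 1.1 | 36.6 |
| grey run | 3.5 | 95.0 |
| grey run | 6.6 | 135.5 |
| grey run | 10 | 154.5 |
| grey run | 15 | 165.5 |

(each reading ± 0.9 mM)

- Overall: L + J -> Q, with X as catalyst.
- Constant volume, constant temperature.
- A reading of a species includes what of it is bound.
- "The second partner" is J.
- An order is taken over about fifteen percent of the charge, up and down.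
- A share of Q counts the Q that was charged too.

- how the opening rate goes with [X] round the charge of the red run: the exponent of the rate at two percent of L gone to Q
- how the opening rate goes with [J] round the charge of the red run: the exponent of the rate at two percent of L gone to Q
- Q in the blue run at 15 min, as a share of the L charged

**Red's curve.** Let f be the fraction of the J charge found as Q. In the red run, f climbs at 0.0382 min⁻¹ between 3.5 min and 6.6 min, but at 0.00742 min⁻¹ between 10 min and 15 min. An exponential fall through these two slopes has the constant 0.220 min⁻¹. The tail beyond the last reading then brings the level to 0.524. So f = level × (1 − exp(−constant × time)), with an opening slope of 0.115 min⁻¹. The knee lies at 4.55 min, where f stands at 0.332. The curve crosses a quarter of the L charge at 4.12 min, though the reading at 3.5 min is already 71.0 mM.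

**The leak.** Taking both draws on J as first order in J, an approximation, red's level is the share of the fall constant that goes into Q, and it stands below one. The remainder, read from the red run as 0.105 min⁻¹, is the leak: the fraction of J lost per minute without giving Q. The ochre run, with half the X, falls more slowly than red, with constant 0.180 min⁻¹. Its readings give a leak of 0.114 min⁻¹.

**Blue reckoned.** Between 1.1 min and 6.6 min, the red run gains 12.8 mM min⁻¹. Between 10 min and 15 min, at a Q inside the span red crossed, the ochre run gains 1.76 mM min⁻¹. That ratio of 7.27 is larger than the ratio of the X charges, so the fall follows the clock rather than Q. The reckoning here therefore adds the charged Q to red's gain, giving 70.4 %.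

**The forecast.** It gives 0.9 in X and 0.6 in J, and it puts blue at 64 % because red's slowing “hints at mild Q inhibition or reversibility”. It stands 6.4 percentage points below the reckoning here.

**The flask.** Blue ends at 70.1 %, with exponents 0.97 in X and 0.73 in J.

    X + L ⇌ XL, settled at all times (0.6160 M⁻¹)
    XL + J ⇌ XLJ, settled at all times (23.70 M⁻¹)
    XLJ → Q + X (3.054 min⁻¹)
    2 L ⇌ L2, settled at all times (3.100 M⁻¹)
    J → Vy (0.1248 min⁻¹)

Q stands on the left of no step, and the leak is J → Vy. With red's rate of 28 mM min⁻¹ at two percent of L turned, the leak puts the Q made in blue at 121 mM, and the blue flask made 120 mM. In the grey run, the rate of 36 mM min⁻¹ at that same amount turned and the same leak put Q made at half the L charge at 9.15 min, and grey reached it at 9.04 min.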